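**Retrosynthetic overview**
- Last bonds made: the two C–O bonds of the side-chain diol, taken back to the prenyl C=C. The only stereocentre is set there by face-selective oxygen transfer from a chiral dioxirane (one-flask epoxidation–hydration).
- Before that: the O–CH3 bond at C4, from methylation of a 4-hydroxy-2-quinolone.
- First bonds made: N1–C2 and C4–C4a of the pyridone ring, from an N-methylaniline and a prenylmalonate.
- Ring order: ring A (benzene) is bought with the aniline; ring B (pyridone) is the only ring built (step 1); an oxirane is a transient ring inside step 3.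

Assumption: 2,4-dimethoxy-N-methylaniline 1 and diethyl prenylmalonate 2 are taken as catalogue compounds, as is the L-fructose-derived ketone catalyst (otherwise made from L-sorbose).

**Step 1**
Reactants: 1 2,4-dimethoxy-N-methylaniline; 2 diethyl 2-(3-methylbut-2-en-1-yl)propanedioate
Product: 4 4-hydroxy-6,8-dimethoxy-1-methyl-3-(3-methylbut-2-en-1-yl)quinolin-2(1H)-one, via malonamate ester 3 (not isolated)
Conditions: Ph2O, 250 °C, N2, EtOH distilled out, 2 h
Reagents that add atoms: none
Why: Aminolysis of one ester gives anilide 3, which loses the second EtOH to an acylketene that acylates the only free ortho carbon of ring A (thermal aniline–malonate cyclocondensation, a Conrad–Limpach-type ring closure); no stereocentre is formed and the prenyl olefin is left alone in the absence of acid.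

**Step 2**
Reactants: 4 4-hydroxy-6,8-dimethoxy-1-methyl-3-(3-methylbut-2-en-1-yl)quinolin-2(1H)-one
Product: 5 4,6,8-trimethoxy-1-methyl-3-(3-methylbut-2-en-1-yl)quinolin-2(1H)-one
Conditions: TMSCHN2 (1.5 equiv), toluene–MeOH 4:1, 0 °C to rt
Reagents that add atoms: trimethylsilyldiazomethane, C[Si](C)(C)C=[N+]=[N-]
Why: The acidic vinylogous-acid OH protonates the diazoalkane and the resulting ion pair collapses at O4 (diazoalkane O-methylation of an enol), which avoids the C3-methylation typical of MeI/base; the olefin does not react and no stereocentre is formed.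

**Step 3**
Reactants: 5 4,6,8-trimethoxy-1-methyl-3-(3-methylbut-2-en-1-yl)quinolin-2(1H)-one
Product: 7 3-[(2S)-2,3-dihydroxy-3-methylbutyl]-4,6,8-trimethoxy-1-methylquinolin-2(1H)-one, via (S)-oxirane 6 (not isolated)
Conditions: L-fructose-derived Shi ketone (1,2:4,5-di-O-isopropylidene-β-L-erythro-2,3-hexodiulo-2,6-pyranose, 30 mol %), KHSO5 (as 2KHSO5·KHSO4·K2SO4, 1.4 equiv), K2CO3, Bu4NHSO4 (4 mol %), MeCN–DMM 1:2/aq. Na2B4O7 buffer (pH 10.5), 0 °C, 2 h; then aq. H2SO4 to 2 M, 0 °C, 30 min; EtOAc extraction at pH 3
Reagents that add atoms: potassium peroxymonosulfate (KHSO5), [K+].[O-]S(=O)(=O)OO; water, O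
Why: Proposed new method: a one-flask, metal-free catalytic asymmetric dihydroxylation of a prenyl group that sits next to a lactam. Stage 1 is a Shi-type epoxidation: the dioxirane formed from the L-fructose-derived ketone and KHSO5 transfers oxygen through the spiro transition state to the olefin face that gives the (2S)-oxirane 6 (the D-fructose-derived enantiomer gives (R)-oxiranes from RCH2CH=CMe2 olefins), and this sets the only stereocentre. Stage 2 is an acid-catalysed oxirane hydration run at 2 M acid, where the quinolone carbonyl is O-protonated and so cannot open the oxirane at the secondary carbon (the 5-exo anchimeric path that would invert the centre); water then attacks the tertiary carbon in an SN1-like opening and the C–O bond at the stereocentre is never broken. Any oxirane still captured by the lactam ends as a permanently cationic furo- or pyrano-quinolinium salt that stays in the aqueous layer at pH 3, which costs yield but not ee. Closest known reaction types: chiral-ketone (dioxirane) epoxidation of trisubstituted olefins, acid-catalysed Markovnikov hydration of trisubstituted oxiranes, and the racemic ketone/peroxide one-pot olefin dihydroxylation. What is new is the enantioselective relay in one flask on a prenyl-2-quinolone, where the oxirane is otherwise intercepted by the lactam.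

**Compound list**
1 | 2,4-dimethoxy-N-methylaniline | CNc1ccc(OC)cc1OC | starting material
2 | diethyl 2-(3-methylbut-2-en-1-yl)propanedioate | CCOC(=O)C(CC=C(C)C)C(=O)OCC | starting material
3 | ethyl 2-[(2,4-dimethoxyphenyl)(methyl)carbamoyl]-5-methylhex-4-enoate (racemic malonamate ester) | CCOC(=O)C(CC=C(C)C)C(=O)N(C)c1ccc(OC)cc1OC | intermediate
4 | 4-hydroxy-6,8-dimethoxy-1-methyl-3-(3-methylbut-2-en-1-yl)quinolin-2(1H)-one | COc1cc(OC)c2c(c1)c(O)c(CC=C(C)C)c(=O)n2C | intermediate
5 | 4,6,8-trimethoxy-1-methyl-3-(3-methylbut-2-en-1-yl)quinolin-2(1H)-one | COc1cc(OC)c2c(c1)c(OC)c(CC=C(C)C)c(=O)n2C | intermediate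
6 | 3-{[(2S)-3,3-dimethyloxiran-2-yl]methyl}-4,6,8-trimethoxy-1-methylquinolin-2(1H)-one | COc1cc(OC)c2c(c1)c(OC)c(C[C@H](O3)C3(C)C)c(=O)n2C | intermediate
7 | 3-[(2S)-2,3-dihydroxy-3-methylbutyl]-4,6,8-trimethoxy-1-methylquinolin-2(1H)-one | COc1cc(OC)c2c(c1)c(OC)c(C[C@H](O)C(C)(C)O)c(=O)n2C | target

**Totals**
Total step count: 3. Longest linear sequence: 3 steps (1 or 2 → 4 → 5 → 7).

**Steps most likely to fail**

Risk 1, step 3 (the proposed new step). The ee may fall short for three reasons: the bulky, π-rich quinolone next to the olefin may perturb the spiro transition state; lactam participation may not be fully switched off; and the electron-rich ring A or the 4-methoxy enol ether may suffer under oxidant or acid. The sense of induction rests on the spiro model and must be confirmed by chiral HPLC and rotation. The fallback uses known chemistry, sets out from 5 and comes back at 7; it moves the stereo-determining event to an enantioselective ketone reduction with no oxirane at that stage. First, 5 is oxidised with achiral 1,1,1-trifluoroacetone/KHSO5/NaHCO3 in MeCN–water, and the crude racemic oxirane rac-3-[(3,3-dimethyloxiran-2-yl)methyl]-4,6,8-trimethoxy-1-methylquinolin-2(1H)-one F1 is hydrolysed with aqueous H2SO4 to the racemic diol rac-3-(2,3-dihydroxy-3-methylbutyl)-4,6,8-trimethoxy-1-methylquinolin-2(1H)-one F2. Dess–Martin periodinane (NaHCO3, CH2Cl2, 0 °C) then oxidises only the secondary alcohol to the achiral hydroxy ketone 3-(3-hydroxy-3-methyl-2-oxobutyl)-4,6,8-trimethoxy-1-methylquinolin-2(1H)-one F3. Finally, Corey–Bakshi–Shibata reduction with (R)-2-methyl-CBS-oxazaborolidine ((R)-1-methyl-3,3-diphenyltetrahydro-1H,3H-pyrrolo[1,2-c][1,3,2]oxazaborole, 20 mol %) and catecholborane in toluene at −78 °C gives 7. The tertiary OH is capped as a hydride-free borate, so the large CMe2O group and the small CH2-quinolone group are clearly differentiated, and the (R)-catalyst gives the (S)-carbinol.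

Risk 2, step 1. The amine is a hindered secondary aniline (N-methyl plus ortho-methoxy), the ring-closing carbon is meta to both methoxy groups, and the prenyl group may cyclise onto the 4-OH at 250 °C. The fallback sets out from 1 and comes back at 5, building the core first and adding the prenyl group last. Acylation of 1 with Meldrum's acid (toluene, 100 °C) gives 3-[(2,4-dimethoxyphenyl)(methyl)amino]-3-oxopropanoic acid F4. Eaton's reagent (P2O5 in MeSO3H, 70 °C) closes this to 4-hydroxy-6,8-dimethoxy-1-methylquinolin-2(1H)-one F5. O-Methylation as in step 2 gives 4,6,8-trimethoxy-1-methylquinolin-2(1H)-one F6. n-BuLi (THF, −78 °C) removes the C3 proton between the methoxy group and the carbonyl to give (4,6,8-trimethoxy-1-methyl-2-oxo-1,2-dihydroquinolin-3-yl)lithium F7, which is alkylated with 1-bromo-3-methylbut-2-ene to give 5. This also bypasses step 2.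

Risk 3, step 2. The enolate is ambident, so methylation could occur at the lactam oxygen (giving the 2-methoxy-4-quinolone) or at C3. The fallback sets out from 4 and comes back at 5. It replaces electrophilic methylation by a redox-dehydrative Mitsunobu etherification with MeOH (PPh3, DIAD, THF, 0 °C), in which the enol acts as the acidic partner and C-methylation is not possible. It makes no new compound, F0.

**Further compounds**
F1 | step 3 | rac-3-[(3,3-dimethyloxiran-2-yl)methyl]-4,6,8-trimethoxy-1-methylquinolin-2(1H)-one | COc1cc(OC)c2c(c1)c(OC)c(CC3OC3(C)C)c(=O)n2C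
F2 | step 3 | rac-3-(2,3-dihydroxy-3-methylbutyl)-4,6,8-trimethoxy-1-methylquinolin-2(1H)-one | COc1cc(OC)c2c(c1)c(OC)c(CC(O)C(C)(C)O)c(=O)n2C
F3 | step 3 | 3-(3-hydroxy-3-methyl-2-oxobutyl)-4,6,8-trimethoxy-1-methylquinolin-2(1H)-one | COc1cc(OC)c2c(c1)c(OC)c(CC(=O)C(C)(C)O)c(=O)n2C
F4 | step 1 | 3-[(2,4-dimethoxyphenyl)(methyl)amino]-3-oxopropanoic acid | OC(=O)CC(=O)N(C)c1ccc(OC)cc1OC
F5 | step 1 | 4-hydroxy-6,8-dimethoxy-1-methylquinolin-2(1H)-one | COc1cc(OC)c2c(c1)c(O)cc(=O)n2C
F6 | step 1 | 4,6,8-trimethoxy-1-methylquinolin-2(1H)-one | COc1cc(OC)c2c(c1)c(OC)cc(=O)n2C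
F7 | step 1 | (4,6,8-trimethoxy-1-methyl-2-oxo-1,2-dihydroquinolin-3-yl)lithium | COc1cc(OC)c2c(c1)c(OC)c([Li])c(=O)n2C
F0 | step 2 | none | none
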